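**Strategy**

The target is 5-O-caffeoyl-4-O-malonylquinic acid. The plan rests on cutting the C4–C5 bond of the cyclohexane ring (C1–C6): C4 sits next to the C3 carbonyl and C5 carries a hydroxyl, so the ring hides an aldol retron inside a citrate-like chain C5–C6–C1–C2–C3. One L-proline-catalysed operation turns an acyclic keto aldehyde into the carbocycle, forms C4–C5, sets C4 and C5 (O4/O5 trans) and leaves O3 (ketone), O4 (PMB ether) and O5 (free hydroxyl) distinguished. The precursor, built on (S)-malic acid (C1, C5, C6, C7), is a PMB ester with O1 silylated, a CH2CHO arm and a CH2C(=O)CH2OPMB arm.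

Key step: step 9

Remark: quinic acid numbering is used throughout (C1 carries the carboxyl; O1, O3 and O4 lie on one face of the ring, O5 and the carboxyl on the other); "quinate" means the (−)-quinic acid configuration; PMB = 4-methoxybenzyl, TES = triethylsilyl, TBS = tert-butyldimethylsilyl, MOM = methoxymethyl; 3-bromo-2-(bromomethyl)prop-1-ene is taken as a commercial reagent.

**Route**

Step 1
Reactants: 1 (S)-malic acid; 2 pivalaldehyde
Product: 3 2-[(2S,4S)-2-tert-butyl-5-oxo-1,3-dioxolan-4-yl]acetic acid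
Conditions: TsOH·H2O (cat.), H2SO4 (cat.), pentane, reflux with azeotropic removal of water; recrystallisation
Reagents that add atoms: none
Why: Acid-catalysed acetalisation of the α-hydroxy acid unit (dioxolanone formation, first stage of self-regeneration of stereocentres) should give the cis acetal, whose new acetal centre (2S) is set under thermodynamic control by the malate centre and secured by crystallisation.

Step 2
Reactants: 4 4-methoxybenzyl alcohol; 5 3-bromo-2-(bromomethyl)prop-1-ene
Product: 7 1-({[2-(bromomethyl)prop-2-en-1-yl]oxy}methyl)-4-methoxybenzene, via sodium 4-methoxybenzyl alkoxide 6 (not isolated)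
Conditions: NaH, THF, 0 °C; then 5 (3 equiv), 0 °C → rt
Reagents that add atoms: none
Why: Williamson ether synthesis on a symmetrical bis-allylic dibromide, in which the threefold excess of 5 should hold the reaction at mono-substitution and direct and allylic displacement give the same product.

Step 3
Reactants: 3 2-[(2S,4S)-2-tert-butyl-5-oxo-1,3-dioxolan-4-yl]acetic acid; 7 1-({[2-(bromomethyl)prop-2-en-1-yl]oxy}methyl)-4-methoxybenzene
Product: 9 2-[(2S,4S)-2-tert-butyl-4-(2-{[(4-methoxybenzyl)oxy]methyl}prop-2-en-1-yl)-5-oxo-1,3-dioxolan-4-yl]acetic acid, via dilithium enolate carboxylate 8 (not isolated)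
Conditions: LiN(SiMe3)2 (2.2 equiv), THF, −78 °C; then 7, −78 → −20 °C; 1 M HCl
Reagents that add atoms: none
Why: Enolate alkylation of the dioxolanone dianion (self-regeneration of stereocentres), in which the carboxylate shields its own α-CH2 and the allylic bromide should enter the enolate face opposite the tert-butyl group, so that the quaternary centre (the later C1) forms with overall retention of the malate configuration.

Step 4
Reactants: 9 2-[(2S,4S)-2-tert-butyl-4-(2-{[(4-methoxybenzyl)oxy]methyl}prop-2-en-1-yl)-5-oxo-1,3-dioxolan-4-yl]acetic acid; 4 4-methoxybenzyl alcohol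
Product: 11 (3S)-3-hydroxy-4-[(4-methoxybenzyl)oxy]-3-(2-{[(4-methoxybenzyl)oxy]methyl}prop-2-en-1-yl)-4-oxobutanoic acid, via lithium 4-methoxybenzyl alkoxide 10 (not isolated)
Conditions: 4 (3 equiv), n-BuLi (2.5 equiv), THF, −78 → 0 °C; then 9, 0 °C → rt; 1 M HCl, 0 °C
Reagents that add atoms: none
Why: Transesterification of the acylal lactone by a lithium benzylic alkoxide, in which one equivalent of alkoxide deprotonates the acid, the excess attacks the lithium-activated lactone carbonyl faster than the side-chain carboxylate can and the hemiacetal alkoxide collapses to pivalaldehyde, should give the PMB ester and the free tertiary alcohol without touching the stereocentre.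

Step 5
Reactants: 11 (3S)-3-hydroxy-4-[(4-methoxybenzyl)oxy]-3-(2-{[(4-methoxybenzyl)oxy]methyl}prop-2-en-1-yl)-4-oxobutanoic acid
Product: 12 4-methoxybenzyl (2S)-4-(ethylsulfanyl)-2-hydroxy-2-(2-{[(4-methoxybenzyl)oxy]methyl}prop-2-en-1-yl)-4-oxobutanoate
Conditions: EtSH (3 equiv), EDC·HCl, DMAP (cat.), CH2Cl2, 0 °C → rt
Reagents that add atoms: ethanethiol, CCS
Why: Steglich-type carbodiimide coupling with a thiol, in which the unhindered side-chain acid is activated and trapped by excess ethanethiol while the tertiary hydroxyl is too hindered to compete.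

Step 6
Reactants: 12 4-methoxybenzyl (2S)-4-(ethylsulfanyl)-2-hydroxy-2-(2-{[(4-methoxybenzyl)oxy]methyl}prop-2-en-1-yl)-4-oxobutanoate
Product: 13 4-methoxybenzyl (2S)-4-(ethylsulfanyl)-2-(2-{[(4-methoxybenzyl)oxy]methyl}prop-2-en-1-yl)-4-oxo-2-[(triethylsilyl)oxy]butanoate
Conditions: Et3SiOTf, 2,6-lutidine, CH2Cl2, −78 → 0 °C
Reagents that add atoms: triethylsilyl trifluoromethanesulfonate, CC[Si](CC)(CC)OS(=O)(=O)C(F)(F)F
Why: Silylation of a tertiary alcohol with a silyl triflate and a hindered pyridine base, which caps the hydroxyl that would otherwise sit β to both carbonyl groups of the cyclisation substrate and could leave, trigger retro-aldol cleavage or hydrogen-bond the aldehyde in competition with the catalyst.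

Step 7
Reactants: 13 4-methoxybenzyl (2S)-4-(ethylsulfanyl)-2-(2-{[(4-methoxybenzyl)oxy]methyl}prop-2-en-1-yl)-4-oxo-2-[(triethylsilyl)oxy]butanoate
Product: 15 4-methoxybenzyl (2S)-2-[2-(ethylsulfanyl)-2-oxoethyl]-5-[(4-methoxybenzyl)oxy]-4-oxo-2-[(triethylsilyl)oxy]pentanoate, via secondary ozonide 14 (not isolated)
Conditions: O3, CH2Cl2, −78 °C (Sudan Red 7B end point); then PPh3, −78 °C → rt
Reagents that add atoms: ozone, [O-][O+]=O
Why: Ozonolysis with reductive work-up, in which the electron-rich 1,1-disubstituted alkene should react far faster than the anisole rings or the thioester when the gas flow is stopped at the indicator end point, delivering the α-alkoxy ketone.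

Step 8
Reactants: 15 4-methoxybenzyl (2S)-2-[2-(ethylsulfanyl)-2-oxoethyl]-5-[(4-methoxybenzyl)oxy]-4-oxo-2-[(triethylsilyl)oxy]pentanoate
Product: 16 4-methoxybenzyl (2R)-5-[(4-methoxybenzyl)oxy]-4-oxo-2-(2-oxoethyl)-2-[(triethylsilyl)oxy]pentanoate
Conditions: Et3SiH, Pd/C (10 wt %), acetone, rt
Reagents that add atoms: none
Why: Fukuyama reduction, in which palladium inserts into the acyl–sulfur bond and the silane delivers hydride so that the reaction should stop at the aldehyde, while the ketone, the benzylic ether and ester and the silyl ether are inert in an aprotic solvent.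

Step 9
Reactants: 16 4-methoxybenzyl (2R)-5-[(4-methoxybenzyl)oxy]-4-oxo-2-(2-oxoethyl)-2-[(triethylsilyl)oxy]pentanoate
Product: 18 4-methoxybenzyl 4-O-(4-methoxybenzyl)-1-O-(triethylsilyl)-3-dehydroquinate, via C3–C4 proline enamine 17 (not isolated)
Conditions: L-proline (30 mol %), DMSO (0.05 M), rt
Reagents that add atoms: none
Why: Proposed new method: L-proline condenses with the C3 ketone, and only the enamine across C3–C4 can reach the C5 aldehyde through a six-membered transition state (the C2–C3 enamine and the aldehyde enamine could only close four-membered rings), so C4 adds to C5 while the catalyst's carboxylic acid hydrogen-bonds the aldehyde oxygen, and hydrolysis of the iminium releases 18. The closest known reactions are the Hajos–Parrish-type intramolecular enamine aldol and proline-catalysed aldol additions of α-oxygenated ketones, which have not been combined on a citrate-type keto aldehyde. The cyclohexane ring closes in the 6-(enolendo)-exo-trig mode. C4 (S) is set by the E enamine (OPMB trans to nitrogen) reacting on the face that carries the carboxylic acid of the (S)-catalyst, and C5 (R) by the aldehyde geometry in which the C6 tether is gauche to C3 and the carbonyl oxygen points to that acid, which places O4 and O5 trans. The step needs chemoselectivity for the ketone enamine and the correct sense relative to C1: the first is secured by ring size and dilution, the second by catalyst control, helped by the silylated O1 (no retro-aldol, no dehydration, no internal hydrogen bond to the aldehyde) and by a product chair with the ester, O4 and O5 all equatorial, so that reversible aldolisation should converge on the same isomer.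

Step 10
Reactants: 19 caffeic acid
Product: 21 (E)-3-[3,4-bis(methoxymethoxy)phenyl]prop-2-enoic acid, via methoxymethyl ester 20 (not isolated)
Conditions: MeOCH2Cl (3.5 equiv), i-Pr2NEt, CH2Cl2, 0 °C → rt; then LiOH, THF/MeOH/H2O, rt; 1 M HCl to pH 4, 0 °C
Reagents that add atoms: chloromethyl methyl ether, COCCl; lithium hydroxide, [Li+].[OH-]
Why: Methoxymethylation of both phenols and the carboxylate followed by saponification of the labile methoxymethyl ester alone is a standard protection sequence (acetal ether formation, ester hydrolysis) that leaves the E alkene untouched.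

Step 11
Reactants: 18 4-methoxybenzyl 4-O-(4-methoxybenzyl)-1-O-(triethylsilyl)-3-dehydroquinate; 21 (E)-3-[3,4-bis(methoxymethoxy)phenyl]prop-2-enoic acid
Product: 22 4-methoxybenzyl 5-O-[(E)-3,4-bis(methoxymethoxy)cinnamoyl]-4-O-(4-methoxybenzyl)-1-O-(triethylsilyl)-3-dehydroquinate
Conditions: EDC·HCl, DMAP (0.2 equiv), CH2Cl2, 0 °C
Reagents that add atoms: none
Why: Steglich esterification at O5, the only free hydroxyl, where low temperature and little DMAP should keep the β-acyloxy ketone from eliminating.

Step 12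
Reactants: 22 4-methoxybenzyl 5-O-[(E)-3,4-bis(methoxymethoxy)cinnamoyl]-4-O-(4-methoxybenzyl)-1-O-(triethylsilyl)-3-dehydroquinate
Product: 23 4-methoxybenzyl 5-O-[(E)-3,4-bis(methoxymethoxy)cinnamoyl]-4-O-(4-methoxybenzyl)-1-O-(triethylsilyl)quinate
Conditions: Zn(BH4)2, Et2O/CH2Cl2, −20 → 0 °C; aq. NH4Cl
Reagents that add atoms: none
Why: Chelation-controlled borohydride reduction, in which zinc ties the C3 carbonyl to the equatorial O4 ether and the axial silyloxy group on C1 blocks the α face, so that hydride should add from the β face and set C3 (R) with its axial hydroxyl cis to O4, while Zn(BH4)2 leaves the esters and the enoate alone.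

Step 13
Reactants: 23 4-methoxybenzyl 5-O-[(E)-3,4-bis(methoxymethoxy)cinnamoyl]-4-O-(4-methoxybenzyl)-1-O-(triethylsilyl)quinate
Product: 24 4-methoxybenzyl 5-O-[(E)-3,4-bis(methoxymethoxy)cinnamoyl]-3-O-(tert-butyldimethylsilyl)-4-O-(4-methoxybenzyl)-1-O-(triethylsilyl)quinate
Conditions: t-BuMe2SiOTf, 2,6-lutidine, CH2Cl2, −78 → −20 °C
Reagents that add atoms: tert-butyldimethylsilyl trifluoromethanesulfonate, CC(C)(C)[Si](C)(C)OS(=O)(=O)C(F)(F)F
Why: Silyl triflate silylation of the single free hydroxyl, which is axial and hindered and therefore needs the triflate, at a temperature at which the aryl MOM acetals and the esters should be unaffected.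

Step 14
Reactants: 24 4-methoxybenzyl 5-O-[(E)-3,4-bis(methoxymethoxy)cinnamoyl]-3-O-(tert-butyldimethylsilyl)-4-O-(4-methoxybenzyl)-1-O-(triethylsilyl)quinate
Product: 25 4-methoxybenzyl 5-O-[(E)-3,4-bis(methoxymethoxy)cinnamoyl]-3-O-(tert-butyldimethylsilyl)-1-O-(triethylsilyl)quinate
Conditions: DDQ, CH2Cl2/pH 7 phosphate buffer (10:1), 0 °C → rt
Reagents that add atoms: none
Why: Oxidative cleavage of a PMB ether by DDQ (benzylic hydride abstraction, then hydrolysis of the hemiacetal), which should be much faster than attack on the PMB ester, whose benzylic cation would carry an acyloxy group, or on the deactivated cinnamate ring.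

Step 15
Reactants: 25 4-methoxybenzyl 5-O-[(E)-3,4-bis(methoxymethoxy)cinnamoyl]-3-O-(tert-butyldimethylsilyl)-1-O-(triethylsilyl)quinate; 26 Meldrum's acid
Product: 27 4-methoxybenzyl 5-O-[(E)-3,4-bis(methoxymethoxy)cinnamoyl]-3-O-(tert-butyldimethylsilyl)-4-O-(carboxyacetyl)-1-O-(triethylsilyl)quinate
Conditions: toluene, 85 °C
Reagents that add atoms: none
Why: Thermal ring-opening acylation of an alcohol by Meldrum's acid gives the malonic half ester directly with loss of acetone under neutral conditions, which should spare the silyl and MOM ethers and limit acyl migration.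

Step 16
Reactants: 27 4-methoxybenzyl 5-O-[(E)-3,4-bis(methoxymethoxy)cinnamoyl]-3-O-(tert-butyldimethylsilyl)-4-O-(carboxyacetyl)-1-O-(triethylsilyl)quinate
Product: 28 5-O-[(E)-caffeoyl]-4-O-malonylquinic acid (CNP0286789.1)
Conditions: CF3CO2H/CH2Cl2/H2O (10:10:1), anisole, 0 °C → rt
Reagents that add atoms: none
Why: Global acidolysis, in which trifluoroacetic acid cleaves the PMB ester (cation trapped by anisole), both silyl ethers and the two aryl MOM acetals, while the esters of the secondary alcohols, the malonic half ester and the E enoate should be stable to acid at room temperature.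

**Compound list**

1 | (S)-malic acid | O[C@@H](CC(=O)O)C(=O)O | starting material
2 | pivalaldehyde (2,2-dimethylpropanal) | CC(C)(C)C=O | starting material
3 | 2-[(2S,4S)-2-tert-butyl-5-oxo-1,3-dioxolan-4-yl]acetic acid (cis) | CC(C)(C)[C@H]1O[C@@H](CC(=O)O)C(=O)O1 | intermediate
4 | 4-methoxybenzyl alcohol | COc1ccc(CO)cc1 | starting material
5 | 3-bromo-2-(bromomethyl)prop-1-ene | C=C(CBr)CBr | starting material
6 | sodium 4-methoxybenzyl alkoxide (not isolated) | COc1ccc(C[O-])cc1.[Na+] | intermediate
7 | 1-({[2-(bromomethyl)prop-2-en-1-yl]oxy}methyl)-4-methoxybenzene | C=C(CBr)COCc1ccc(OC)cc1 | intermediate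
8 | dilithium enolate carboxylate of 3 (not isolated) | CC(C)(C)[C@H]1OC(CC(=O)[O-])=C([O-])O1.[Li+].[Li+] | intermediate
9 | 2-[(2S,4S)-2-tert-butyl-4-(2-{[(4-methoxybenzyl)oxy]methyl}prop-2-en-1-yl)-5-oxo-1,3-dioxolan-4-yl]acetic acid (tert-butyl cis to CH2CO2H) | CC(C)(C)[C@H]1O[C@](CC(=O)O)(CC(=C)COCc2ccc(OC)cc2)C(=O)O1 | intermediate
10 | lithium 4-methoxybenzyl alkoxide (not isolated) | COc1ccc(C[O-])cc1.[Li+] | intermediate
11 | (3S)-3-hydroxy-4-[(4-methoxybenzyl)oxy]-3-(2-{[(4-methoxybenzyl)oxy]methyl}prop-2-en-1-yl)-4-oxobutanoic acid | O[C@](CC(=O)O)(CC(=C)COCc1ccc(OC)cc1)C(=O)OCc1ccc(OC)cc1 | intermediate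
12 | 4-methoxybenzyl (2S)-4-(ethylsulfanyl)-2-hydroxy-2-(2-{[(4-methoxybenzyl)oxy]methyl}prop-2-en-1-yl)-4-oxobutanoate | CCSC(=O)C[C@@](O)(CC(=C)COCc1ccc(OC)cc1)C(=O)OCc1ccc(OC)cc1 | intermediate
13 | 4-methoxybenzyl (2S)-4-(ethylsulfanyl)-2-(2-{[(4-methoxybenzyl)oxy]methyl}prop-2-en-1-yl)-4-oxo-2-[(triethylsilyl)oxy]butanoate | CCSC(=O)C[C@@](O[Si](CC)(CC)CC)(CC(=C)COCc1ccc(OC)cc1)C(=O)OCc1ccc(OC)cc1 | intermediate
14 | secondary ozonide (1,2,4-trioxolane) of 13, mixture of epimers at the trioxolane carbon (not isolated) | CCSC(=O)C[C@@](O[Si](CC)(CC)CC)(CC1(COCc2ccc(OC)cc2)OCOO1)C(=O)OCc1ccc(OC)cc1 | intermediate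
15 | 4-methoxybenzyl (2S)-2-[2-(ethylsulfanyl)-2-oxoethyl]-5-[(4-methoxybenzyl)oxy]-4-oxo-2-[(triethylsilyl)oxy]pentanoate | CCSC(=O)C[C@@](O[Si](CC)(CC)CC)(CC(=O)COCc1ccc(OC)cc1)C(=O)OCc1ccc(OC)cc1 | intermediate
16 | 4-methoxybenzyl (2R)-5-[(4-methoxybenzyl)oxy]-4-oxo-2-(2-oxoethyl)-2-[(triethylsilyl)oxy]pentanoate (key-step precursor) | O=CC[C@@](O[Si](CC)(CC)CC)(CC(=O)COCc1ccc(OC)cc1)C(=O)OCc1ccc(OC)cc1 | intermediate
17 | (E)-enamine of 16 with L-proline across C3–C4 (not isolated) | O=CC[C@@](O[Si](CC)(CC)CC)(C/C(=C\OCc1ccc(OC)cc1)N1CCC[C@H]1C(=O)O)C(=O)OCc1ccc(OC)cc1 | intermediate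
18 | 4-methoxybenzyl 4-O-(4-methoxybenzyl)-1-O-(triethylsilyl)-3-dehydroquinate (1R,4S,5R in quinic acid numbering; key-step product) | COc1ccc(CO[C@@H]2C(=O)C[C@@](O[Si](CC)(CC)CC)(C(=O)OCc3ccc(OC)cc3)C[C@H]2O)cc1 | intermediate
19 | caffeic acid | O=C(O)/C=C/c1ccc(O)c(O)c1 | starting material
20 | methoxymethyl (E)-3-[3,4-bis(methoxymethoxy)phenyl]prop-2-enoate (not isolated) | COCOC(=O)/C=C/c1ccc(OCOC)c(OCOC)c1 | intermediate
21 | (E)-3-[3,4-bis(methoxymethoxy)phenyl]prop-2-enoic acid | O=C(O)/C=C/c1ccc(OCOC)c(OCOC)c1 | intermediate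
22 | 4-methoxybenzyl 5-O-[(E)-3,4-bis(methoxymethoxy)cinnamoyl]-4-O-(4-methoxybenzyl)-1-O-(triethylsilyl)-3-dehydroquinate | COc1ccc(CO[C@@H]2C(=O)C[C@@](O[Si](CC)(CC)CC)(C(=O)OCc3ccc(OC)cc3)C[C@H]2OC(=O)/C=C/c3ccc(OCOC)c(OCOC)c3)cc1 | intermediate
23 | 4-methoxybenzyl 5-O-[(E)-3,4-bis(methoxymethoxy)cinnamoyl]-4-O-(4-methoxybenzyl)-1-O-(triethylsilyl)quinate | COc1ccc(CO[C@@H]2[C@H](O)C[C@@](O[Si](CC)(CC)CC)(C(=O)OCc3ccc(OC)cc3)C[C@H]2OC(=O)/C=C/c3ccc(OCOC)c(OCOC)c3)cc1 | intermediate
24 | 4-methoxybenzyl 5-O-[(E)-3,4-bis(methoxymethoxy)cinnamoyl]-3-O-(tert-butyldimethylsilyl)-4-O-(4-methoxybenzyl)-1-O-(triethylsilyl)quinate | COc1ccc(CO[C@@H]2[C@H](O[Si](C)(C)C(C)(C)C)C[C@@](O[Si](CC)(CC)CC)(C(=O)OCc3ccc(OC)cc3)C[C@H]2OC(=O)/C=C/c3ccc(OCOC)c(OCOC)c3)cc1 | intermediate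
25 | 4-methoxybenzyl 5-O-[(E)-3,4-bis(methoxymethoxy)cinnamoyl]-3-O-(tert-butyldimethylsilyl)-1-O-(triethylsilyl)quinate | O[C@@H]1[C@H](O[Si](C)(C)C(C)(C)C)C[C@@](O[Si](CC)(CC)CC)(C(=O)OCc2ccc(OC)cc2)C[C@H]1OC(=O)/C=C/c1ccc(OCOC)c(OCOC)c1 | intermediate
26 | Meldrum's acid (2,2-dimethyl-1,3-dioxane-4,6-dione) | CC1(C)OC(=O)CC(=O)O1 | starting material
27 | 4-methoxybenzyl 5-O-[(E)-3,4-bis(methoxymethoxy)cinnamoyl]-3-O-(tert-butyldimethylsilyl)-4-O-(carboxyacetyl)-1-O-(triethylsilyl)quinate | O=C(O)CC(=O)O[C@@H]1[C@H](O[Si](C)(C)C(C)(C)C)C[C@@](O[Si](CC)(CC)CC)(C(=O)OCc2ccc(OC)cc2)C[C@H]1OC(=O)/C=C/c1ccc(OCOC)c(OCOC)c1 | intermediate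
28 | 5-O-[(E)-caffeoyl]-4-O-malonylquinic acid, (1S,3R,4R,5R) (CNP0286789.1) | O=C(O)CC(=O)O[C@@H]1[C@H](O)C[C@@](O)(C(=O)O)C[C@H]1OC(=O)/C=C/c1ccc(O)c(O)c1 | target

**Step count**

Total: 16 steps. Longest linear sequence: 14 steps (steps 1, 3–9 and 11–16, from (S)-malic acid).

**Steps most likely to fail**

Step 9 (key step, proposed new method). The aldehyde may be consumed through its own enamine (intermolecular self-aldolisation) before the ketone enamine closes the ring. The C1 centre may also erode the facial selectivity of the catalyst, because the catalyst-preferred transition state starts from a chair with the C1 ester axial. The β-hydroxy ketone may dehydrate. The fallback replaces enamine catalysis by a Lewis acid closure of a preformed enol silane, all known chemistry, and sets out from keto thioester 15. Soft enolisation with t-BuMe2SiOTf and Et3N in CH2Cl2 at −78 °C should give, on the more acidic and less hindered C4 side, the (Z)-silyl enol ether of 15 F1. Fukuyama reduction (Et3SiH, Pd/C, acetone) would then unveil the aldehyde only after the nucleophile is fixed, giving the enol silane aldehyde F2. BF3·OEt2 in CH2Cl2 at −78 °C would close the ring by an intramolecular Mukaiyama aldol addition and, after aqueous work-up, return to 18; the trans isomer would be separated if the open transition state gives a mixture.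

Step 12. Hydride may be delivered from the α face if zinc chelation is weak, which would give the C3 epimer, or the β-acyloxy ketone may eliminate under the Lewis acidic conditions. The fallback changes the order of events and sets out from 18. Reduction before acylation with the bulky LiBH(s-Bu)3 (THF, −78 °C), which can only attack equatorially and meets no enoate, should give the diol 4-methoxybenzyl 4-O-(4-methoxybenzyl)-1-O-(triethylsilyl)quinate F3. Steglich esterification with 21 (EDC·HCl, DMAP, 0 °C) should then take place at the equatorial O5, not at the axial O3, which is shielded by the syn-axial silyloxy group, and the route is rejoined at 23.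

Step 15. Acylation of the hindered O4 may be slow at a temperature at which the caffeoyl group can migrate from O5 to O4 or the silyl group from O3 to O4. The fallback uses a protected malonyl donor under carbodiimide activation at low temperature and sets out from 25. Coupling with 3-tert-butoxy-3-oxopropanoic acid (EDC·HCl, DMAP cat., CH2Cl2, 0 °C; acyl ketene pathway) should give the tert-butyl malonate diester F4. Its tert-butyl ester falls together with the other acid-labile groups under the conditions of step 16, so the route is rejoined at 28.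

**Further compounds**

F1 | step 9 | (Z)-tert-butyldimethylsilyl enol ether of 15 across C3–C4 | CCSC(=O)C[C@@](O[Si](CC)(CC)CC)(C/C(O[Si](C)(C)C(C)(C)C)=C/OCc1ccc(OC)cc1)C(=O)OCc1ccc(OC)cc1
F2 | step 9 | (Z)-tert-butyldimethylsilyl enol ether of 16 across C3–C4 (enol silane aldehyde) | O=CC[C@@](O[Si](CC)(CC)CC)(C/C(O[Si](C)(C)C(C)(C)C)=C/OCc1ccc(OC)cc1)C(=O)OCc1ccc(OC)cc1
F3 | step 12 | 4-methoxybenzyl 4-O-(4-methoxybenzyl)-1-O-(triethylsilyl)quinate | COc1ccc(CO[C@@H]2[C@H](O)C[C@@](O[Si](CC)(CC)CC)(C(=O)OCc3ccc(OC)cc3)C[C@H]2O)cc1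
F4 | step 15 | 4-methoxybenzyl 5-O-[(E)-3,4-bis(methoxymethoxy)cinnamoyl]-4-O-(3-tert-butoxy-3-oxopropanoyl)-3-O-(tert-butyldimethylsilyl)-1-O-(triethylsilyl)quinate | CC(C)(C)OC(=O)CC(=O)O[C@@H]1[C@H](O[Si](C)(C)C(C)(C)C)C[C@@](O[Si](CC)(CC)CC)(C(=O)OCc2ccc(OC)cc2)C[C@H]1OC(=O)/C=C/c1ccc(OCOC)c(OCOC)c1
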